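**Plan**

- Retrosynthesis: the three O-protecting groups are removed first, then the C-3–C-1' bond is cut (Suzuki–Miyaura) to a 3-iodo-6,8-diprenylchromone and an 8-borylated 2,2-dimethylchromene. In the chromene, the pyran ring is cut at C-4–C-4a and C-2–C-3, leading back to an aryl isopropenyl ether and ethyl vinyl ether.
- Enabling feature: in ring B, O-2' already carries the gem-dimethyl carbon, so its O-aryl oxocarbenium ion (C-3'=C-2'–O+=CMe2) is a cationic 2-oxadiene. C-3' lies between O-2' and O-4' (doubly activated) and C-1' is blocked, so a two-carbon enol ether can close the pyran only at C-3'.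
- Forward, ring B part: monosilylation of 4-bromoresorcinol, O-isopropenylation, polar [4+2] annulation with loss of ethanol (dimethylpyran ring), bromine–boron exchange.
- Forward, ring A part: double C-prenylation of phloracetophenone, MOM protection, enaminone, iodocyclisation (pyranone ring C).
- Union by Suzuki–Miyaura coupling, then desilylation and MOM removal.
- Stereochemistry: the target has no stereocentre and no stereogenic alkene; the one transient stereocentre (C-4 of the ethoxychroman) is racemic and is eliminated.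

Key step: step 3

**Route**

Step 1
Reactants: 1 4-bromobenzene-1,3-diol (4-bromoresorcinol)
Product: 2 2-bromo-5-(triisopropylsilyloxy)phenol
Conditions: iPr3SiCl (1.05 equiv), imidazole (2.2 equiv), CH2Cl2, 0 °C
Reagents that add atoms: triisopropylsilyl chloride, CC(C)[Si](Cl)(C(C)C)C(C)C
Why: Sterically controlled O-silylation of a phenol: the bulky silyl chloride should take the hydroxyl para to bromine and leave the one flanked by bromine free.

Step 2
Reactants: 2 2-bromo-5-(triisopropylsilyloxy)phenol
Product: 3 [4-bromo-3-(prop-1-en-2-yloxy)phenoxy]triisopropylsilane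
Conditions: isopropenylboronic acid pinacol ester (2 equiv), Cu(OAc)2 (0.3 equiv), pyridine (3 equiv), 4 Å MS, CH2Cl2, O2 (1 atm), rt; chromatography on Et3N-deactivated silica
Reagents that add atoms: 4,4,5,5-tetramethyl-2-(prop-1-en-2-yl)-1,3,2-dioxaborolane, CC(=C)B1OC(C)(C)C(C)(C)O1
Why: Chan–Lam oxidative O-alkenylation of a phenol with an alkenylboronate (divalent copper catalyst, oxygen as terminal oxidant) should install the acid-sensitive isopropenyl ether under neutral conditions that leave the aryl bromide and the silyl ether untouched.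

Step 3
Reactants: 3 [4-bromo-3-(prop-1-en-2-yloxy)phenoxy]triisopropylsilane
Product: 6 8-bromo-2,2-dimethyl-5-(triisopropylsilyloxy)-2H-chromene, via α-chloro ether 4 (not isolated), via 4-ethoxychroman 5 (not isolated)
Conditions: HCl (1.0 equiv, 2 M in Et2O), CH2Cl2, −78 °C; 2,6-di-tert-butyl-4-methylpyridine (1.1 equiv), ethyl vinyl ether (1.5 equiv), then AgOTf (1.1 equiv, slow addition), −78 to −40 °C; filter, aq. NaHCO3; then TsOH·H2O (0.3 equiv), PhMe, 80 °C
Reagents that add atoms: ethyl vinyl ether, C=COCC
Why: Proposed new method: HCl adds to the isopropenyl ether to give the tertiary α-chloro ether 4, AgOTf removes chloride (the promoter pair AgOTf/hindered pyridine known from glycosyl halide activation) and the resulting O-aryl oxocarbenium ion, a cationic 2-oxadiene C-3'=C-2'–O+=CMe2, is attacked at carbon by the CH2 terminus of ethyl vinyl ether (new C-2–C-3 bond of the pyran) to give an ethoxycarbenium ion that alkylates C-3' of ring B (new C-4–C-4a bond), the proton going to the pyridine base. The closest known reaction type is the oxa-Povarov reaction (formal inverse-demand [4+2] of aldehyde-derived aryl oxocarbenium ions with alkenes) and, on nitrogen, the Povarov reaction of N-aryl iminium ions with ethyl vinyl ether; not shown so far are the ketone-derived gem-dimethyl oxocarbenium ion and the enol ether partner on oxygen. The pyran ring closes by a Friedel–Crafts attack of the arene on the ethoxycarbenium carbon that is 6-exo-trig with respect to the C=O+ bond; TsOH then ionises the benzylic ether of 5, which is flanked by two ortho oxygens, and loss of a proton from C-3 (E1) gives the chromene. The C-4 stereocentre of 5 forms racemic and is erased in the elimination, so nothing has to be controlled. Regioselectivity is secured by the substrate, since the tether reaches only the positions ortho to O-2', C-1' carries bromine and C-3' is activated by O-2' and O-4'. Chemoselectivity (one vinyl ether per cation) should follow from the pre-formed chloro ether as the only cation source, slow addition of the silver salt and the fast intramolecular capture, with the hindered base keeping the medium free of protons that would start vinyl ether oligomerisation.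

Step 4
Reactants: 6 8-bromo-2,2-dimethyl-5-(triisopropylsilyloxy)-2H-chromene
Product: 7 2-[2,2-dimethyl-5-(triisopropylsilyloxy)-2H-chromen-8-yl]-4,4,5,5-tetramethyl-1,3,2-dioxaborolane
Conditions: n-BuLi (1.1 equiv), THF, −78 °C; 2-isopropoxy-4,4,5,5-tetramethyl-1,3,2-dioxaborolane (1.3 equiv), −78 °C to rt; aq. NH4Cl
Reagents that add atoms: 2-isopropoxy-4,4,5,5-tetramethyl-1,3,2-dioxaborolane, CC(C)OB1OC(C)(C)C(C)(C)O1
Why: Bromine–lithium exchange followed by borylation: the exchange at −78 °C should be faster than any deprotonation of the chromene, and the aryllithium, stabilised by the ortho ring oxygen, is trapped by the isopropoxyboronate.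

Step 5
Reactants: 8 1-(2,4,6-trihydroxyphenyl)ethanone (phloracetophenone)
Product: 9 1-[2,4,6-trihydroxy-3,5-bis(3-methylbut-2-enyl)phenyl]ethanone
Conditions: prenyl bromide (2.1 equiv), KOH (2.1 equiv), H2O, 0 °C to rt
Reagents that add atoms: 1-bromo-3-methylbut-2-ene (prenyl bromide), CC(C)=CCBr
Why: Base-mediated C-allylation of an ambident phloroglucinol phenoxide in water, the established way to 3,5-diprenylacylphloroglucinols, should place one prenyl group on each free ring carbon.

Step 6
Reactants: 9 1-[2,4,6-trihydroxy-3,5-bis(3-methylbut-2-enyl)phenyl]ethanone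
Product: 10 1-[2-hydroxy-4,6-bis(methoxymethoxy)-3,5-bis(3-methylbut-2-enyl)phenyl]ethanone
Conditions: MOMCl (2.3 equiv), iPr2NEt (3 equiv), CH2Cl2, 0 °C to rt
Reagents that add atoms: chloromethyl methyl ether, COCCl
Why: O-alkylation to MOM acetals (Williamson-type): the 4-OH and one of the two equivalent ortho hydroxyls should react, while the last hydroxyl is hydrogen-bonded to the ketone and stays free.

Step 7
Reactants: 10 1-[2-hydroxy-4,6-bis(methoxymethoxy)-3,5-bis(3-methylbut-2-enyl)phenyl]ethanone
Product: 11 (E)-3-(dimethylamino)-1-[2-hydroxy-4,6-bis(methoxymethoxy)-3,5-bis(3-methylbut-2-enyl)phenyl]prop-2-en-1-one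
Conditions: Me2NCH(OMe)2 (3 equiv), PhMe, 90 °C
Reagents that add atoms: N,N-dimethylformamide dimethyl acetal, COC(OC)N(C)C
Why: Enaminone formation by condensation of the methyl ketone with the amide acetal; the E geometry is the thermodynamic one of the push–pull alkene.

Step 8
Reactants: 11 (E)-3-(dimethylamino)-1-[2-hydroxy-4,6-bis(methoxymethoxy)-3,5-bis(3-methylbut-2-enyl)phenyl]prop-2-en-1-one
Product: 12 3-iodo-5,7-bis(methoxymethoxy)-6,8-bis(3-methylbut-2-enyl)-4H-chromen-4-one
Conditions: I2 (1.05 equiv), CHCl3, 0 °C to rt; aq. Na2S2O3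
Reagents that add atoms: iodine, II
Why: Gammill-type iodocyclisation: iodination of the enaminone α-carbon, attack of the phenol on the iminium carbon and loss of dimethylamine should give the 3-iodochromone, the strongly nucleophilic enaminone being expected to consume the single equivalent of iodine before the prenyl alkenes react.

Step 9
Reactants: 12 3-iodo-5,7-bis(methoxymethoxy)-6,8-bis(3-methylbut-2-enyl)-4H-chromen-4-one; 7 2-[2,2-dimethyl-5-(triisopropylsilyloxy)-2H-chromen-8-yl]-4,4,5,5-tetramethyl-1,3,2-dioxaborolane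
Product: 13 3-[2,2-dimethyl-5-(triisopropylsilyloxy)-2H-chromen-8-yl]-5,7-bis(methoxymethoxy)-6,8-bis(3-methylbut-2-enyl)-4H-chromen-4-one
Conditions: Pd(OAc)2 (5 mol %), SPhos (10 mol %), K2CO3 (3 equiv), 1,4-dioxane/H2O (5:1), 70 °C
Reagents that add atoms: none
Why: Suzuki–Miyaura coupling of a 3-iodochromone with an arylboronate is the standard isoflavone assembly, and the biarylphosphine ligand should cope with the ortho-alkoxy boronate.

Step 10
Reactants: 13 3-[2,2-dimethyl-5-(triisopropylsilyloxy)-2H-chromen-8-yl]-5,7-bis(methoxymethoxy)-6,8-bis(3-methylbut-2-enyl)-4H-chromen-4-one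
Product: 14 3-(5-hydroxy-2,2-dimethyl-2H-chromen-8-yl)-5,7-bis(methoxymethoxy)-6,8-bis(3-methylbut-2-enyl)-4H-chromen-4-one
Conditions: Bu4NF (1.2 equiv), AcOH (1.2 equiv), THF, 0 °C
Reagents that add atoms: none
Why: Fluoride-induced desilylation of the aryl silyl ether, buffered with acetic acid so that the chromone is not exposed to basic fluoride.

Step 11
Reactants: 14 3-(5-hydroxy-2,2-dimethyl-2H-chromen-8-yl)-5,7-bis(methoxymethoxy)-6,8-bis(3-methylbut-2-enyl)-4H-chromen-4-one
Product: 15 Kanzonol L, 5,7-dihydroxy-3-(5-hydroxy-2,2-dimethyl-2H-chromen-8-yl)-6,8-bis(3-methylbut-2-enyl)-4H-chromen-4-one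
Conditions: 3 M aq. HCl, MeOH, 45 °C, stopped at full conversion
Reagents that add atoms: none
Why: Acid-catalysed methanolysis of the two MOM acetals, the usual way to unmask prenylated polyphenols, which under these mild conditions should leave the prenyl groups and the 2H-chromene intact.

**Compound list**

1 | 4-bromobenzene-1,3-diol (4-bromoresorcinol) | Oc1ccc(Br)c(O)c1 | starting material
2 | 2-bromo-5-(triisopropylsilyloxy)phenol | CC(C)[Si](Oc1ccc(Br)c(O)c1)(C(C)C)C(C)C | intermediate
3 | [4-bromo-3-(prop-1-en-2-yloxy)phenoxy]triisopropylsilane | C=C(C)Oc1cc(O[Si](C(C)C)(C(C)C)C(C)C)ccc1Br | intermediate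
4 | [4-bromo-3-(2-chloropropan-2-yloxy)phenoxy]triisopropylsilane (α-chloro ether, not isolated) | CC(C)(Cl)Oc1cc(O[Si](C(C)C)(C(C)C)C(C)C)ccc1Br | intermediate
5 | racemic 8-bromo-4-ethoxy-2,2-dimethyl-5-(triisopropylsilyloxy)chromane (4-ethoxychroman, not isolated) | CCOC1CC(C)(C)Oc2c(Br)ccc(O[Si](C(C)C)(C(C)C)C(C)C)c12 | intermediate
6 | 8-bromo-2,2-dimethyl-5-(triisopropylsilyloxy)-2H-chromene | CC1(C)C=Cc2c(O[Si](C(C)C)(C(C)C)C(C)C)ccc(Br)c2O1 | intermediate
7 | 2-[2,2-dimethyl-5-(triisopropylsilyloxy)-2H-chromen-8-yl]-4,4,5,5-tetramethyl-1,3,2-dioxaborolane | CC1(C)C=Cc2c(O[Si](C(C)C)(C(C)C)C(C)C)ccc(B3OC(C)(C)C(C)(C)O3)c2O1 | intermediate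
8 | 1-(2,4,6-trihydroxyphenyl)ethanone (phloracetophenone) | CC(=O)c1c(O)cc(O)cc1O | starting material
9 | 1-[2,4,6-trihydroxy-3,5-bis(3-methylbut-2-enyl)phenyl]ethanone | CC(=O)c1c(O)c(CC=C(C)C)c(O)c(CC=C(C)C)c1O | intermediate
10 | 1-[2-hydroxy-4,6-bis(methoxymethoxy)-3,5-bis(3-methylbut-2-enyl)phenyl]ethanone | CC(=O)c1c(O)c(CC=C(C)C)c(OCOC)c(CC=C(C)C)c1OCOC | intermediate
11 | (E)-3-(dimethylamino)-1-[2-hydroxy-4,6-bis(methoxymethoxy)-3,5-bis(3-methylbut-2-enyl)phenyl]prop-2-en-1-one | CN(C)/C=C/C(=O)c1c(O)c(CC=C(C)C)c(OCOC)c(CC=C(C)C)c1OCOC | intermediate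
12 | 3-iodo-5,7-bis(methoxymethoxy)-6,8-bis(3-methylbut-2-enyl)-4H-chromen-4-one | O=c1c(I)coc2c(CC=C(C)C)c(OCOC)c(CC=C(C)C)c(OCOC)c12 | intermediate
13 | 3-[2,2-dimethyl-5-(triisopropylsilyloxy)-2H-chromen-8-yl]-5,7-bis(methoxymethoxy)-6,8-bis(3-methylbut-2-enyl)-4H-chromen-4-one | O=c1c(-c2ccc(O[Si](C(C)C)(C(C)C)C(C)C)c3c2OC(C)(C)C=C3)coc2c(CC=C(C)C)c(OCOC)c(CC=C(C)C)c(OCOC)c12 | intermediate
14 | 3-(5-hydroxy-2,2-dimethyl-2H-chromen-8-yl)-5,7-bis(methoxymethoxy)-6,8-bis(3-methylbut-2-enyl)-4H-chromen-4-one | O=c1c(-c2ccc(O)c3c2OC(C)(C)C=C3)coc2c(CC=C(C)C)c(OCOC)c(CC=C(C)C)c(OCOC)c12 | intermediate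
15 | Kanzonol L | CC(C)=CCc1c(O)c(CC=C(C)C)c2occ(-c3ccc(O)c4c3OC(C)(C)C=C4)c(=O)c2c1O | target

**Summary**

Total step count: 11. Longest linear sequence: 7 steps (steps 1, 2, 3, 4, 9, 10, 11; the ring A branch, steps 5–8 then 9–11, is equally long).

Steps most likely to fail:

1. Step 3 (key step). The ethoxycarbenium ion formed after the first C–C bond may add further vinyl ether instead of closing the ring. The tertiary oxocarbenium ion may also lose a proton back to the isopropenyl ether, and closure at the position between two oxygen substituents, one a bulky silyl ether, may be slow. The fallback sets out from 2 and returns at 6. O-Alkylation of 2 with 3-chloro-3-methylbut-1-yne (CuCl2·2H2O cat., DBU, MeCN, 0 °C) should give {4-bromo-3-[(2-methylbut-3-yn-2-yl)oxy]phenoxy}triisopropylsilane F1. Heating F1 (N,N-diethylaniline, 180 °C) should give 6 by aryl propargyl ether Claisen rearrangement, 1,5-hydrogen shift and oxa-6π electrocyclisation, the bromine again leaving only C-3' open. This closes the pyran at the O–C bond instead of at the two C–C bonds.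

2. Step 8. Iodine may be consumed by the prenyl double bonds (iodoetherification with the free hydroxyl next to a prenyl group) in competition with the enaminone. The fallback avoids electrophilic halogen altogether; it sets out from 10 and 6 and returns at 15. Compound 10 is converted (NaH, MOMCl, DMF) into 1-[2,4,6-tris(methoxymethoxy)-3,5-bis(3-methylbut-2-enyl)phenyl]ethanone F2. Palladium-catalysed ketone α-arylation of F2 with bromide 6 (Pd(OAc)2, XPhos, K3PO4, PhMe, 90 °C) should give the deoxybenzoin 2-[2,2-dimethyl-5-(triisopropylsilyloxy)-2H-chromen-8-yl]-1-[2,4,6-tris(methoxymethoxy)-3,5-bis(3-methylbut-2-enyl)phenyl]ethanone F3. Removal of the silyl and MOM groups (Bu4NF/AcOH, then HCl/MeOH) should give 2-(5-hydroxy-2,2-dimethyl-2H-chromen-8-yl)-1-[2,4,6-trihydroxy-3,5-bis(3-methylbut-2-enyl)phenyl]ethanone F4. Ring closure of F4 with N,N-dimethylformamide dimethyl acetal (THF, 60 °C), the classical deoxybenzoin route to isoflavones, should give 15 directly.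

3. Step 5. The double C-prenylation may lack chemo- and regioselectivity (O-alkylation, mono-, geminal and triple alkylation). The fallback sets out from 8 and returns at 9. Bis-O-allylation of 8 (allyl bromide, K2CO3, acetone, reflux) should give 1-[2-hydroxy-4,6-bis(prop-2-enyloxy)phenyl]ethanone F5. Double aromatic Claisen rearrangement of F5 (N,N-diethylaniline, 200 °C), in which ortho migration and ortho migration followed by a Cope shift converge, should give 1-[2,4,6-trihydroxy-3,5-bis(prop-2-enyl)phenyl]ethanone F6. Cross-metathesis of F6 with 2-methylbut-2-ene (second-generation Grubbs catalyst, CH2Cl2, 40 °C) should then turn both allyl groups into prenyl groups to give 9.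

**Further compounds**

F1 | step 3 | {4-bromo-3-[(2-methylbut-3-yn-2-yl)oxy]phenoxy}triisopropylsilane | C#CC(C)(C)Oc1cc(O[Si](C(C)C)(C(C)C)C(C)C)ccc1Br
F2 | step 8 | 1-[2,4,6-tris(methoxymethoxy)-3,5-bis(3-methylbut-2-enyl)phenyl]ethanone | CC(=O)c1c(OCOC)c(CC=C(C)C)c(OCOC)c(CC=C(C)C)c1OCOC
F3 | step 8 | 2-[2,2-dimethyl-5-(triisopropylsilyloxy)-2H-chromen-8-yl]-1-[2,4,6-tris(methoxymethoxy)-3,5-bis(3-methylbut-2-enyl)phenyl]ethanone | COCOc1c(CC=C(C)C)c(OCOC)c(CC=C(C)C)c(OCOC)c1C(=O)Cc1ccc(O[Si](C(C)C)(C(C)C)C(C)C)c2c1OC(C)(C)C=C2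
F4 | step 8 | 2-(5-hydroxy-2,2-dimethyl-2H-chromen-8-yl)-1-[2,4,6-trihydroxy-3,5-bis(3-methylbut-2-enyl)phenyl]ethanone | O=C(Cc1ccc(O)c2c1OC(C)(C)C=C2)c1c(O)c(CC=C(C)C)c(O)c(CC=C(C)C)c1O
F5 | step 5 | 1-[2-hydroxy-4,6-bis(prop-2-enyloxy)phenyl]ethanone | CC(=O)c1c(O)cc(OCC=C)cc1OCC=C
F6 | step 5 | 1-[2,4,6-trihydroxy-3,5-bis(prop-2-enyl)phenyl]ethanone | CC(=O)c1c(O)c(CC=C)c(O)c(CC=C)c1O
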